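**Retrosynthetic overview**
1. The target is a verticillane (bicyclo[9.3.1]pentadecane) butenolide. The C6 acetate comes from a C6 enone by reagent-controlled reduction, and the 12-membered ring is closed last at C5–C6 by a carbonyl-ene reaction that also creates the C4 exocyclic methylene.
2. Ring A and the butenolide are disconnected together at C11–C15, C12–C13 and the lactone C–O bond, giving the ring-opened limonene keto aldehyde 3 and the γ-hydroxy ynoate 9. They are joined by an iron-hydride radical conjugate addition/aldol annulation.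
3. Enabling feature: in ring A the tetrasubstituted C11=C12 bond is the α,β-bond of the C18 lactone carbonyl. Its β-carbon C11 carries the gem-dimethyl carbon C15 (a tertiary radical site) and its α-carbon C12 carries C13 (a former aldehyde carbon). C1 with its isopropenyl, CH2CHO and CH2CH2COCH3 arms is ring-opened (R)-limonene.
4. Stereocentres: C1 from (R)-limonene oxide, C10 by catalytic asymmetric alkynylation, C6 by Corey–Bakshi–Shibata reduction; the 7E alkene comes from the commercial enynol.
5. Ring order: ring A and the lactone together (step 5), then the 12-membered ring (step 11).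

Key step: step 5

Remark on numbering: verticillane numbering is used. C1 and C11 are the bridgeheads, C2–C10 the nine-carbon bridge, C12–C14 the three-carbon bridge, and C15 the one-carbon bridge carrying the C16 and C17 methyls. C18 is on C12 (the lactone carbonyl), C19 on C8 and C20 on C4. TBS = tert-butyldimethylsilyl.
Assumption: (S,S)-ProPhenol is taken as the ligand enantiomer that gives the (4R)-carbinol 9; if the sense of induction is the opposite, the (R,R)-ligand is used.

**Route**

Step 1
Reactants: 1 (+)-(4R)-limonene 1,2-oxide (commercial cis/trans mixture)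
Product: 3 (3R)-6-oxo-3-(prop-1-en-2-yl)heptanal, via limonene-1,2-diol 2 (not isolated)
Conditions: H5IO6, THF/H2O, 0 °C to rt
Reagents that add atoms: water, O
Why: Aqueous periodic acid should hydrolyse both epoxide diastereomers to the 1,2-diol and cleave it (Malaprade glycol cleavage) without touching the isopropenyl group, and the future C1 stereocentre is not involved.

Step 2
Reactants: 4 (2E)-3-methylpent-2-en-4-yn-1-ol
Product: 5 tert-butyl(dimethyl){[(2E)-3-methylpent-2-en-4-yn-1-yl]oxy}silane
Conditions: TBSCl, imidazole, CH2Cl2, 0 °C to rt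
Reagents that add atoms: tert-butyldimethylsilyl chloride, CC(C)(C)[Si](C)(C)Cl
Why: Standard silylation of a primary allylic alcohol, needed so that only the C10 hydroxyl is free in the key step.

Step 3
Reactants: 5 tert-butyl(dimethyl){[(2E)-3-methylpent-2-en-4-yn-1-yl]oxy}silane
Product: 7 (3E)-5-(TBSO)-3-methylpent-3-enal, via dienylborane 6 (not isolated)
Conditions: Cy2BH, THF, 0 °C; then H2O2, aq. pH 7 phosphate buffer, 0 °C
Reagents that add atoms: hydrogen peroxide, OO
Why: Anti-Markovnikov hydroboration of the terminal alkyne by the bulky dialkylborane (the trisubstituted alkene is spared) and buffered oxidation should give the enol and hence the β,γ-unsaturated aldehyde, which is used at once to avoid conjugation.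

Step 4
Reactants: 7 (3E)-5-(TBSO)-3-methylpent-3-enal; 8 methyl prop-2-ynoate (methyl propiolate)
Product: 9 methyl (4R,6E)-8-(TBSO)-4-hydroxy-6-methyloct-6-en-2-ynoate
Conditions: Me2Zn, (S,S)-ProPhenol (20 mol %), Ph3PO, toluene, 4 °C
Reagents that add atoms: none
Why: Catalytic asymmetric alkynylation (zinc alkynylide addition under ProPhenol control) sets C10 as R by reagent control, and the mild dialkylzinc medium should not isomerise the aldehyde.

Step 5
Reactants: 3 (3R)-6-oxo-3-(prop-1-en-2-yl)heptanal; 9 methyl (4R,6E)-8-(TBSO)-4-hydroxy-6-methyloct-6-en-2-ynoate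
Product: 11 (3R,5R)-3-[(2E)-4-(TBSO)-2-methylbut-2-en-1-yl]-7-hydroxy-4,4-dimethyl-5-(3-oxobutyl)-4,5,6,7-tetrahydro-2-benzofuran-1(3H)-one (C7 epimers), via hydroxy ester 10 (not isolated)
Conditions: 3 (2 equiv), Fe(acac)3 (30 mol %), PhSiH3, EtOH/(CH2OH)2, 40 °C; then PPTS, CH2Cl2, rt
Reagents that add atoms: none
Why: Proposed new method: hydrogen atom transfer from the iron hydride (formed from Fe(acac)3 and PhSiH3) to the isopropenyl group of 3 gives the tertiary C15 radical, which adds to the ester-polarised β-carbon C11 of ynoate 9 (Giese addition, bond C11–C15), and the α-ester vinyl radical is reduced by divalent iron to the allenolate, whose C12 attacks the C13 aldehyde (intramolecular aldol, bond C12–C13); the closest known reaction type is the iron-hydride-initiated radical conjugate addition/aldol annulation of γ,δ-unsaturated aldehydes with enones and enoates, here carried from alkene to alkyne acceptors so that the ring alkene is kept. Ring A closes 6-exo-trig at the formyl carbon with the C11=C12 bond endocyclic, and the butenolide closes by 5-exo-trig lactonisation of the C10 hydroxyl on the ester, which the ring alkene holds cis, with loss of methanol. No lasting stereocentre is created: C1 (from limonene) and C10 (from 9, C–O bond untouched) are carried through, and the C13 carbinol forms as an epimer mixture that steps 6 and 7 remove. The step needs hydrogen atom transfer to the 1,1-disubstituted alkene only, which the much lower reactivity of the trisubstituted C7=C8 alkene and of the electron-poor alkyne secures, and radical attack at C11 and not C12, which the ester secures by polarising the alkyne and stabilising the radical at C12. Ring closure must outrun hydrogen abstraction by the vinyl radical, which fast electron transfer to this strongly oxidising radical and the six-membered geometry should favour.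

Step 6
Reactants: 11 (3R,5R)-3-[(2E)-4-(TBSO)-2-methylbut-2-en-1-yl]-7-hydroxy-4,4-dimethyl-5-(3-oxobutyl)-4,5,6,7-tetrahydro-2-benzofuran-1(3H)-one (C7 epimers)
Product: 12 (3R,5R)-7-bromo-3-[(2E)-4-(TBSO)-2-methylbut-2-en-1-yl]-4,4-dimethyl-5-(3-oxobutyl)-4,5,6,7-tetrahydro-2-benzofuran-1(3H)-one (C7 epimers)
Conditions: CBr4, PPh3, CH2Cl2, 0 °C
Reagents that add atoms: carbon tetrabromide, BrC(Br)(Br)Br
Why: Appel reaction of the only free hydroxyl (secondary, allylic) by direct displacement, since SN2' attack at the fully substituted C11 next to the quaternary C15 is blocked; the configuration at C13 is irrelevant.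

Step 7
Reactants: 12 (3R,5R)-7-bromo-3-[(2E)-4-(TBSO)-2-methylbut-2-en-1-yl]-4,4-dimethyl-5-(3-oxobutyl)-4,5,6,7-tetrahydro-2-benzofuran-1(3H)-one
Product: 13 (3R,5S)-3-[(2E)-4-(TBSO)-2-methylbut-2-en-1-yl]-4,4-dimethyl-5-(3-oxobutyl)-4,5,6,7-tetrahydro-2-benzofuran-1(3H)-one
Conditions: Bu3SnH, AIBN, toluene, 80 °C
Reagents that add atoms: none
Why: Tin hydride radical dehalogenation, in which the C13–C12–C11 allyl radical should take hydrogen at the less hindered C13 terminus and so keep the tetrasubstituted alkene conjugated with the lactone (the C5 descriptor changes only through the priority rules).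

Step 8
Reactants: 13 (3R,5S)-3-[(2E)-4-(TBSO)-2-methylbut-2-en-1-yl]-4,4-dimethyl-5-(3-oxobutyl)-4,5,6,7-tetrahydro-2-benzofuran-1(3H)-one
Product: 14 (3R,5R)-3-[(2E)-4-(TBSO)-2-methylbut-2-en-1-yl]-4,4-dimethyl-5-(3-methylbut-3-en-1-yl)-4,5,6,7-tetrahydro-2-benzofuran-1(3H)-one
Conditions: Zn, CH2Br2, TiCl4, THF/CH2Cl2, 0 °C to rt
Reagents that add atoms: dibromomethane, BrCBr
Why: Takai–Lombardo methylenation converts the methyl ketone chemoselectively beside the lactone under non-basic conditions, so the base-sensitive γ-stereocentre C10 should stay intact.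

Step 9
Reactants: 14 (3R,5R)-3-[(2E)-4-(TBSO)-2-methylbut-2-en-1-yl]-4,4-dimethyl-5-(3-methylbut-3-en-1-yl)-4,5,6,7-tetrahydro-2-benzofuran-1(3H)-one
Product: 15 (3R,5R)-3-[(2E)-4-hydroxy-2-methylbut-2-en-1-yl]-4,4-dimethyl-5-(3-methylbut-3-en-1-yl)-4,5,6,7-tetrahydro-2-benzofuran-1(3H)-one
Conditions: HF·pyridine, THF/pyridine, 0 °C
Reagents that add atoms: none
Why: Fluoride cleavage of the primary silyl ether under buffered conditions that do not open or epimerise the lactone.

Step 10
Reactants: 15 (3R,5R)-3-[(2E)-4-hydroxy-2-methylbut-2-en-1-yl]-4,4-dimethyl-5-(3-methylbut-3-en-1-yl)-4,5,6,7-tetrahydro-2-benzofuran-1(3H)-one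
Product: 16 (3R,5R)-4,4-dimethyl-5-(3-methylbut-3-en-1-yl)-3-[(2E)-2-methyl-4-oxobut-2-en-1-yl]-4,5,6,7-tetrahydro-2-benzofuran-1(3H)-one
Conditions: MnO2, CH2Cl2, rt
Reagents that add atoms: none
Why: MnO2 oxidises allylic alcohols selectively and without E/Z isomerisation.

Step 11
Reactants: 16 (3R,5R)-4,4-dimethyl-5-(3-methylbut-3-en-1-yl)-3-[(2E)-2-methyl-4-oxobut-2-en-1-yl]-4,5,6,7-tetrahydro-2-benzofuran-1(3H)-one
Product: 17 (1R,7E,10R)-6-hydroxyverticilla-4(20),7,11-trien-18,10-olide (C6 epimers)
Conditions: Me2AlCl (2.5 equiv), CH2Cl2 (1 mM), −78 to −20 °C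
Reagents that add atoms: none
Why: Lewis acid promoted intramolecular carbonyl-ene reaction of type 2, in which the terminal methylene of the 1,1-disubstituted alkene attacks the aldehyde and a hydrogen of the freely rotating methyl group is transferred, should close the 12-membered ring at C5–C6 and unveil the C4 exocyclic methylene in the same step; C6 forms under macrocyclic control and both epimers are carried on because step 12 erases it.

Step 12
Reactants: 17 (1R,7E,10R)-6-hydroxyverticilla-4(20),7,11-trien-18,10-olide (C6 epimers)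
Product: 18 (1R,7E,10R)-6-oxoverticilla-4(20),7,11-trien-18,10-olide
Conditions: Dess–Martin periodinane, NaHCO3, CH2Cl2, 0 °C
Reagents that add atoms: none
Why: Buffered Dess–Martin oxidation converges both C6 epimers on the enone under conditions that should not move the skipped exocyclic alkene into conjugation.

Step 13
Reactants: 18 (1R,7E,10R)-6-oxoverticilla-4(20),7,11-trien-18,10-olide
Product: 19 (1R,6S,7E,10R)-6-hydroxyverticilla-4(20),7,11-trien-18,10-olide
Conditions: (R)-2-methyl-CBS-oxazaborolidine, catecholborane, toluene, −78 °C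
Reagents that add atoms: none
Why: Corey–Bakshi–Shibata reduction, in which the oxazaborolidine distinguishes the large trisubstituted alkenyl group from the C5 methylene and delivers hydride to give the (6S)-allylic alcohol by reagent control, while catecholborane at low temperature spares the alkenes and the lactone.

Step 14
Reactants: 19 (1R,6S,7E,10R)-6-hydroxyverticilla-4(20),7,11-trien-18,10-olide
Product: 20 (1R,6S,7E,10R)-6-acetoxyverticilla-4(20),7,11-trien-18,10-olide (CNP0289913.1)
Conditions: Ac2O, DMAP, pyridine, CH2Cl2, 0 °C to rt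
Reagents that add atoms: acetic anhydride, CC(=O)OC(C)=O
Why: Acylation of the secondary allylic alcohol proceeds with retention at C6 and gives the target.

**Compound list**
1 | (+)-(4R)-limonene 1,2-oxide (cis/trans mixture) | CC12OC1C[C@@H](CC2)C(C)=C | starting material
2 | (4R)-1-methyl-4-(prop-1-en-2-yl)cyclohexane-1,2-diol (limonene-1,2-diol) | CC1(O)C(O)C[C@@H](CC1)C(C)=C | intermediate
3 | (3R)-6-oxo-3-(prop-1-en-2-yl)heptanal | O=CC[C@@H](CCC(C)=O)C(C)=C | intermediate
4 | (2E)-3-methylpent-2-en-4-yn-1-ol | OC/C=C(C)/C#C | starting material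
5 | tert-butyl(dimethyl){[(2E)-3-methylpent-2-en-4-yn-1-yl]oxy}silane | CC(C)(C)[Si](C)(C)OC/C=C(C)/C#C | intermediate
6 | dicyclohexyl[(1E,3E)-5-(TBSO)-3-methylpenta-1,3-dien-1-yl]borane | CC(C)(C)[Si](C)(C)OC/C=C(C)/C=C/B(C1CCCCC1)C1CCCCC1 | intermediate
7 | (3E)-5-(TBSO)-3-methylpent-3-enal | CC(C)(C)[Si](C)(C)OC/C=C(C)/CC=O | intermediate
8 | methyl prop-2-ynoate (methyl propiolate) | COC(=O)C#C | starting material
9 | methyl (4R,6E)-8-(TBSO)-4-hydroxy-6-methyloct-6-en-2-ynoate | COC(=O)C#C[C@@H](C/C(C)=C/CO[Si](C)(C)C(C)(C)C)O | intermediate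
10 | methyl (4R)-2-[(1R,3E)-5-(TBSO)-1-hydroxy-3-methylpent-3-en-1-yl]-6-hydroxy-3,3-dimethyl-4-(3-oxobutyl)cyclohex-1-ene-1-carboxylate (C6 epimers) | CC(=O)CC[C@@H]1CC(O)C(C(=O)OC)=C([C@@H](C/C(C)=C/CO[Si](C)(C)C(C)(C)C)O)C1(C)C | intermediate
11 | (3R,5R)-3-[(2E)-4-(TBSO)-2-methylbut-2-en-1-yl]-7-hydroxy-4,4-dimethyl-5-(3-oxobutyl)-4,5,6,7-tetrahydro-2-benzofuran-1(3H)-one (C7 epimers) | CC(=O)CC[C@@H]1CC(O)C2=C([C@@H](C/C(C)=C/CO[Si](C)(C)C(C)(C)C)OC2=O)C1(C)C | intermediate
12 | (3R,5R)-7-bromo-3-[(2E)-4-(TBSO)-2-methylbut-2-en-1-yl]-4,4-dimethyl-5-(3-oxobutyl)-4,5,6,7-tetrahydro-2-benzofuran-1(3H)-one (C7 epimers) | CC(=O)CC[C@@H]1CC(Br)C2=C([C@@H](C/C(C)=C/CO[Si](C)(C)C(C)(C)C)OC2=O)C1(C)C | intermediate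
13 | (3R,5S)-3-[(2E)-4-(TBSO)-2-methylbut-2-en-1-yl]-4,4-dimethyl-5-(3-oxobutyl)-4,5,6,7-tetrahydro-2-benzofuran-1(3H)-one | CC(=O)CC[C@@H]1CCC2=C([C@@H](C/C(C)=C/CO[Si](C)(C)C(C)(C)C)OC2=O)C1(C)C | intermediate
14 | (3R,5R)-3-[(2E)-4-(TBSO)-2-methylbut-2-en-1-yl]-4,4-dimethyl-5-(3-methylbut-3-en-1-yl)-4,5,6,7-tetrahydro-2-benzofuran-1(3H)-one | C=C(C)CC[C@@H]1CCC2=C([C@@H](C/C(C)=C/CO[Si](C)(C)C(C)(C)C)OC2=O)C1(C)C | intermediate
15 | (3R,5R)-3-[(2E)-4-hydroxy-2-methylbut-2-en-1-yl]-4,4-dimethyl-5-(3-methylbut-3-en-1-yl)-4,5,6,7-tetrahydro-2-benzofuran-1(3H)-one | C=C(C)CC[C@@H]1CCC2=C([C@@H](C/C(C)=C/CO)OC2=O)C1(C)C | intermediate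
16 | (3R,5R)-4,4-dimethyl-5-(3-methylbut-3-en-1-yl)-3-[(2E)-2-methyl-4-oxobut-2-en-1-yl]-4,5,6,7-tetrahydro-2-benzofuran-1(3H)-one | C=C(C)CC[C@@H]1CCC2=C([C@@H](C/C(C)=C/C=O)OC2=O)C1(C)C | intermediate
17 | (1R,7E,10R)-6-hydroxyverticilla-4(20),7,11-trien-18,10-olide (C6 epimers) | C=C1CC[C@@H]2CCC3=C([C@@H](C/C(C)=C/C(O)C1)OC3=O)C2(C)C | intermediate
18 | (1R,7E,10R)-6-oxoverticilla-4(20),7,11-trien-18,10-olide | C=C1CC[C@@H]2CCC3=C([C@@H](C/C(C)=C/C(=O)C1)OC3=O)C2(C)C | intermediate
19 | (1R,6S,7E,10R)-6-hydroxyverticilla-4(20),7,11-trien-18,10-olide | C=C1CC[C@@H]2CCC3=C([C@@H](C/C(C)=C/[C@@H](O)C1)OC3=O)C2(C)C | intermediate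
20 | (1R,6S,7E,10R)-6-acetoxyverticilla-4(20),7,11-trien-18,10-olide (CNP0289913.1) | C=C1CC[C@@H]2CCC3=C([C@@H](C/C(C)=C/[C@@H](OC(C)=O)C1)OC3=O)C2(C)C | target

**Totals and risks**
Total step count: 14. Longest linear sequence: 13 steps (from 4 to 20, steps 2 to 14); the limonene branch joins at step 5 after one step.

Steps most likely to fail:

Step 5 (Proposed new method). What may go wrong: the vinyl radical formed after the first bond may abstract hydrogen (from the silane, the solvent, or by a 1,5-shift from C14) or attack the C7=C8 alkene before it is reduced and closes ring A; addition of the hindered tertiary radical to the internal alkyne may also be slow enough that simple reduction of the isopropenyl group wins. The fallback uses the established alkene version of the annulation and sets out from 9. Semihydrogenation (H2, Pd/CaCO3 poisoned with Pb(OAc)2, quinoline, EtOAc) gives the (Z)-hydroxy enoate F1, which closes spontaneously to the butenolide F2. Compounds 3 and F2 are then joined with Fe(acac)3 and PhSiH3; the tertiary radical adds to C11 anti to the C10 substituent and the lactone enolate closes ring A by aldol reaction, giving the saturated hydroxy lactone F3. Mesylation (MsCl, Et3N) to the mesylate F4 and elimination with DBU give the α-alkylidene lactone F5. Alkene isomerisation with catalytic RhCl3·3H2O in ethanol then moves the double bond into the ring-fusion position, and the fallback comes back to the route at 13.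

Step 11. What may go wrong: oligomerisation in competition with the entropically costly 12-membered closure, hydrogen transfer from C3 instead of the methyl group (giving an endocyclic C3=C4 alkene), or conjugate attack on the enal. The fallback closes the same C5–C6 bond by an intramolecular aldol reaction at the ketone stage and sets out from 13. Desilylation (HF·pyridine) gives the keto alcohol F6 and MnO2 oxidation gives the keto enal F7. Soft enolisation on the methyl side (Cy2BCl, Et3N, CH2Cl2, high dilution, −78 °C) and aldol closure give the macrocyclic hydroxy ketone F8. Silylation (TESOTf, 2,6-lutidine) gives the silyl ether F9, methylenation (Zn, CH2Br2, TiCl4) gives the methylene compound F10, and HF·pyridine removes the silyl group; the fallback comes back to the route at 17.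

Step 13. What may go wrong: poor facial selectivity if the macrocyclic conformation overrides the reagent, or migration of the skipped exocyclic alkene into conjugation at the stage of the ketone 18. The fallback avoids the ketone and sets out from 17. The C6 epimers are separated by chromatography; the (6S)-epimer is 19 and enters step 14, while the (6R)-alcohol F11 is converted by Mitsunobu reaction with acetic acid (PPh3, DIAD, AcOH, THF) with inversion directly into the acetate. The fallback comes back to the route at 19 and at 20.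

Further compounds
F1 | step 5 | methyl (2Z,4R,6E)-8-(TBSO)-4-hydroxy-6-methylocta-2,6-dienoate | COC(=O)/C=C\[C@@H](C/C(C)=C/CO[Si](C)(C)C(C)(C)C)O
F2 | step 5 | (5R)-5-[(2E)-4-(TBSO)-2-methylbut-2-en-1-yl]furan-2(5H)-one | O=C1C=C[C@@H](C/C(C)=C/CO[Si](C)(C)C(C)(C)C)O1
F3 | step 5 | (3R,5R)-3-[(2E)-4-(TBSO)-2-methylbut-2-en-1-yl]-7-hydroxy-4,4-dimethyl-5-(3-oxobutyl)hexahydro-2-benzofuran-1(3H)-one (epimers at C3a, C7 and C7a) | CC(=O)CC[C@@H]1CC(O)C2C([C@@H](C/C(C)=C/CO[Si](C)(C)C(C)(C)C)OC2=O)C1(C)C
F4 | step 5 | methanesulfonate of F3 at the C7 hydroxyl | CC(=O)CC[C@@H]1CC(OS(C)(=O)=O)C2C([C@@H](C/C(C)=C/CO[Si](C)(C)C(C)(C)C)OC2=O)C1(C)C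
F5 | step 5 | (3R,5R)-3-[(2E)-4-(TBSO)-2-methylbut-2-en-1-yl]-4,4-dimethyl-5-(3-oxobutyl)-3a,4,5,6-tetrahydro-2-benzofuran-1(3H)-one (C3a epimers) | CC(=O)CC[C@@H]1CC=C2C([C@@H](C/C(C)=C/CO[Si](C)(C)C(C)(C)C)OC2=O)C1(C)C
F6 | step 11 | (3R,5S)-3-[(2E)-4-hydroxy-2-methylbut-2-en-1-yl]-4,4-dimethyl-5-(3-oxobutyl)-4,5,6,7-tetrahydro-2-benzofuran-1(3H)-one | CC(=O)CC[C@@H]1CCC2=C([C@@H](C/C(C)=C/CO)OC2=O)C1(C)C
F7 | step 11 | (3R,5S)-4,4-dimethyl-3-[(2E)-2-methyl-4-oxobut-2-en-1-yl]-5-(3-oxobutyl)-4,5,6,7-tetrahydro-2-benzofuran-1(3H)-one | CC(=O)CC[C@@H]1CCC2=C([C@@H](C/C(C)=C/C=O)OC2=O)C1(C)C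
F8 | step 11 | (1S,7E,10R)-6-hydroxy-4-oxo-20-norverticilla-7,11-dien-18,10-olide (C6 epimers) | O=C1CC[C@@H]2CCC3=C([C@@H](C/C(C)=C/C(O)C1)OC3=O)C2(C)C
F9 | step 11 | (1S,7E,10R)-4-oxo-6-(triethylsilyloxy)-20-norverticilla-7,11-dien-18,10-olide (C6 epimers) | O=C1CC[C@@H]2CCC3=C([C@@H](C/C(C)=C/C(O[Si](CC)(CC)CC)C1)OC3=O)C2(C)C
F10 | step 11 | (1R,7E,10R)-6-(triethylsilyloxy)verticilla-4(20),7,11-trien-18,10-olide (C6 epimers) | C=C1CC[C@@H]2CCC3=C([C@@H](C/C(C)=C/C(O[Si](CC)(CC)CC)C1)OC3=O)C2(C)C
F11 | step 13 | (1R,6R,7E,10R)-6-hydroxyverticilla-4(20),7,11-trien-18,10-olide | C=C1CC[C@@H]2CCC3=C([C@@H](C/C(C)=C/[C@H](O)C1)OC3=O)C2(C)C
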